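## Structural features

The target is a cis-fused pterocarpan: a chroman (ring A with ring B: O5, C6, C6a, C11a, C11b, C4a) and a 2,3-dihydrobenzofuran (ring C: C6a, C6b, C10a, O11, C11a, with ring D) share the C6a–C11a bond. Pterocarpan numbering is used throughout, and the additional 2,2-dimethyldihydropyran is called ring E. Ring E is fused across C1–C2 of ring A with its oxygen on C1, ortho to C11b, so ring A is a fully differentiated phloroglucinol: O1 in ring E, O3 a free phenol, O5 the ring-B oxygen. Ring D carries one methoxy group at C9, para to C6b. The only stereocentres are the adjacent C6a and C11a, both S with their hydrogens cis, and nothing else in the molecule can relay chirality to them. The fragile sites are the C11a–O11 bond (a benzylic aryl ether on a trioxygenated ring, labile to acid and to hydrogenolysis) and the electron-rich ring A with its free phenol, which is easily oxidised. The real difficulty is absolute control of the contiguous pair, together with the regiochemistry of ring E and the distinction of the three ring-A oxygens. The key step uses the fact that O5=C4a–C11b=C11a is a latent o-quinone methide in ring A, and that C6a=C6 can be an enol ether on ring D held to C11a through O11.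

## Logic of the disconnections

**22 to 21.** Cut: the O3–Si bond. O3 is para to C11b, so a free phenol there would open a para-quinone methide channel during the oxidation; a silyl group carried from the first step avoids this. The forward step must remove silicon without touching the C11a–O11 ether, which calls for buffered fluoride.

**21 to 20.** Cut: C6–H, replaced by C6–O(auxiliary). The acetal oxygen at C6 is what makes the C6a=C6 alkene electron-rich and is where the chirality is attached. The forward step must ionise the exocyclic acetal bond faster than the C11a–O11 bond.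

**20 to 18 (through 19).** Cut: C6a–C11a and O5–C6. Rings B and C and all stereocentres disappear and an open benzyl aryl ether remains. The forward step needs oxidation of the free phenol to the ortho methide, a tether that allows only cis fusion, a single alkene geometry and an auxiliary that truly differentiates the alkene faces. For the last two reasons 18 carries an E enol ether made by a stereospecific coupling and a 2-phenylcyclohexyl group, whose phenyl ring shields one face more effectively than a simple terpene alkyl group would.

**18 to 17.** Cut: O5–H, replaced by O5–allyl. O5 must be masked as an ether during hydride reduction and etherification, and unmasked under neutral conditions that spare the enol ether and the silyl ether.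

**17 to 8 and 16.** Cut: C11a–O11. This splits the molecule into a ring A/E benzylic alcohol and a ring-D phenol of similar size. The forward etherification must run without acid, since both the trioxygenated benzyl alcohol and the enol ether are acid-labile.

**16 to 14 and 15.** Cut: the C6a–C6b vinyl–aryl bond. The alkene geometry is then fixed in 14 before coupling instead of being left to a carbonyl olefination. The forward coupling must tolerate a free ortho hydroxyl and the product must be kept away from acid.

**14 to 13, then 9 and 10.** Cut: C6a–B, then the two enol ether carbons from the auxiliary oxygen. The C6/C6a unit comes from a two-carbon chloroalkene and the stereocentres from a commercial alcohol. Syn hydroboration of the ynol ether must place boron on the terminal carbon.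

**8 to 7 to 6.** Cut: C11a–H (hydride) and O5–allyl. The benzylic alcohol is made only after O5 is etherified, so that no acyl or silyl group can migrate to the new alkoxide. The double bond of ring E must already be saturated before the allyl group is introduced.

**6 to 5, then 2 and 3 (through 4).** Cut: the C4–C3 double bond of ring E, then C2–C(ring E) and O1–C(ring E). The forward sequence is O-propargylation, aromatic Claisen rearrangement and electrocyclisation. The ether must sit on an oxygen ortho to the formyl carbon. With the para oxygen free, alkylation would occur there and the pyran oxygen would end up para to C11b, the wrong ring-E isomer; hence 2 and not 1 is the substrate.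

**2 to 1.** Cut: O3–Si. One bulky silyl group on the most acidic, unhindered hydroxyl both directs ring E and protects O3 to the end.

## Other disconnections considered

Alternative 1: Cut C6a–C6b and C11a–O11 (ring C), separating the ring A/B/E chromene A1 (C6a=C11a double bond) from 2-methoxy-1,4-benzoquinone A2. Forward, on a chiral dichlorotitanium diolate, TiCl2(TADDOLate), C6a of A1 attacks the activated quinone A2 and the neighbouring quinone oxygen closes on C11a, giving the 8-hydroxy-9-methoxy pterocarpan A3.
- In favour: it is convergent and sets ring C and both stereocentres from achiral partners. This annulation of 2H-chromenes with alkoxyquinones is an established entry to pterocarpans, so on precedent it is better than the chosen plan. It needs no auxiliary branch, so it is also better in the number of operations before the key step (A1 is within one annulation step of 6).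
- Against, here: A3 carries a hydroxyl at C8 that the target lacks, so sulfonylation and reductive removal must follow, the latter near the hydrogenolysis-prone C11a–O11 bond. The chiral Lewis acid is needed in stoichiometric amount, and its induction with a trioxygenated, ortho-disubstituted styrene is not assured. The cationic intermediate at C11a and the strong Lewis acid also threaten the silyl ether.
- Comparison: structurally the chosen plan closes ring B as well and gives the correct ring-D pattern directly. Mechanistically a stepwise cationic annulation under reagent control stands against an oxidative cycloaddition under auxiliary control. In step economy the two are about equal (shorter before, longer after the key step).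

Alternative 2: Cut the C2–C bond of ring E at the end of the synthesis. Forward, the pterocarpan 1-O-(1,1-dimethylpropargyl) ether A4 rearranges on heating to the chromene A5.
- In favour: the rearrangement needs no reagent, and its regiochemistry is unambiguous because C2 is the only free ortho position. On reliability it equals step 2 of the chosen plan, and it keeps the early ring-A intermediates simpler.
- Against, here: it does nothing for the stereocentres, so A4 must first be made as a single enantiomer by another method, with three differentiated oxygens on ring A. A5 then needs hydrogenation of the chromene double bond in the presence of the C11a–O11 benzylic ether, which is itself hydrogenolysed under such conditions.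
- Comparison: structurally it addresses ring E only, whereas the chosen plan installs ring E in step 2 before any sensitive function exists. The mechanism is that of step 2. The number of operations for ring E is the same, but they sit late and cost an extra protecting-group operation for O1, so the chosen plan is better in step economy.

Alternative 3: Cut C6a–C11a alone. Forward, the ring-D aryldiazoacetate A6 loses nitrogen on a chiral dirhodium tetracarboxylate, Rh2(O2CR*)4, and the carbene inserts into the benzylic O–CH2 bond to give the cis-dihydrobenzofuran ester A7.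
- In favour: it is catalytic in the chiral element, belongs to a known class of asymmetric C–H insertions for this ring system, and starts from the same kind of benzyl aryl ether as the chosen plan. On precedent and on economy of the chiral source it is better.
- Against, here: only ring C is closed, so ester reduction, desilylation and ring closure must follow. The C6a centre of A7 is alpha to an ester and can epimerise to the trans isomer, which cannot close ring B. The C–H bond is flanked by a 2,6-disubstituted aryl group, and a diazo compound must be handled on scale.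
- Comparison: structurally the chosen plan forms both rings and leaves C6 one reduction from the target. Mechanistically insertion is better understood than the proposed cycloaddition. In step economy the alternative spends one more step after its key step but saves the auxiliary branch, so the two are about equal.

Key step: step 11

Assumption: the facial sense of the auxiliary is assigned from the s-trans enol ether conformer with the carbinol C–H in the alkene plane; if the opposite sense held, the commercial (1R,2S) enantiomer of 9 would be used in step 6 and nothing else would change.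

## Route

Step 1
Reactants: 1 2,4,6-trihydroxybenzaldehyde
Product: 2 2,6-dihydroxy-4-[(triisopropylsilyl)oxy]benzaldehyde
Conditions: TIPSCl (1.05 equiv), imidazole, DMF, 0 °C
Reagents that add atoms: chlorotriisopropylsilane, CC(C)[Si](Cl)(C(C)C)C(C)C
Why: Silyl ether formation; the 4-hydroxyl is the most acidic and the only one not flanked by the formyl group, so the bulky chlorosilane should react there first. The group blocks O4 for step 2 and protects O3 to the end.

Step 2
Reactants: 2 2,6-dihydroxy-4-[(triisopropylsilyl)oxy]benzaldehyde; 3 3-chloro-3-methylbut-1-yne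
Product: 5 7-hydroxy-2,2-dimethyl-5-[(triisopropylsilyl)oxy]-2H-chromene-8-carbaldehyde, via aryl 1,1-dimethylpropargyl ether 4 (not isolated)
Conditions: DBU, CuCl2·2H2O (1 mol%), MeCN, 0 °C; then xylenes, 140 °C
Reagents that add atoms: none
Why: Copper-catalysed O-propargylation of one of the two equivalent ortho hydroxyls, then aromatic propargyl Claisen rearrangement to the only free ortho carbon, enolisation, 1,5-hydrogen shift and oxa-6π electrocyclisation. Because O4 is blocked, the pyran oxygen ends up ortho to the formyl carbon (future C1), as the target requires.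

Step 3
Reactants: 5 7-hydroxy-2,2-dimethyl-5-[(triisopropylsilyl)oxy]-2H-chromene-8-carbaldehyde
Product: 6 7-hydroxy-2,2-dimethyl-5-[(triisopropylsilyl)oxy]chroman-8-carbaldehyde
Conditions: H2 (1 atm), Pd/C (5% Pd), EtOAc, rt
Reagents that add atoms: none
Why: Heterogeneous hydrogenation of the cis-disubstituted styrenic double bond should be much faster than reduction of the electron-rich, hydrogen-bonded aryl aldehyde; the reaction is stopped after one equivalent of hydrogen.

Step 4
Reactants: 6 7-hydroxy-2,2-dimethyl-5-[(triisopropylsilyl)oxy]chroman-8-carbaldehyde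
Product: 7 7-(allyloxy)-2,2-dimethyl-5-[(triisopropylsilyl)oxy]chroman-8-carbaldehyde
Conditions: allyl bromide, K2CO3, acetone, 50 °C
Reagents that add atoms: allyl bromide, C=CCBr
Why: Williamson etherification of the remaining chelated phenol (future O5). Allyl survives hydride and Mitsunobu conditions and can be removed under neutral conditions; it is introduced only after the hydrogenation.

Step 5
Reactants: 7 7-(allyloxy)-2,2-dimethyl-5-[(triisopropylsilyl)oxy]chroman-8-carbaldehyde
Product: 8 {7-(allyloxy)-2,2-dimethyl-5-[(triisopropylsilyl)oxy]chroman-8-yl}methanol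
Conditions: NaBH4, THF–MeOH, 0 °C
Reagents that add atoms: none
Why: Borohydride reduction of the aryl aldehyde gives the benzylic alcohol (future C11a). With an ether on the ortho oxygen no group can migrate to the new alkoxide.

Step 6
Reactants: 9 (1S,2R)-trans-2-phenylcyclohexan-1-ol; 10 trichloroethylene
Product: 13 ethynyl (1S,2R)-2-phenylcyclohexyl ether, via dichlorovinyl ether 11 (not isolated), via lithium alkoxyacetylide 12 (not isolated)
Conditions: KH, THF, 0 °C → rt; then n-BuLi (2.5 equiv), −78 → −40 °C; MeOH
Reagents that add atoms: none
Why: The potassium alkoxide adds to dichloroacetylene formed in the flask from trichloroethylene; n-BuLi then effects elimination and chlorine–lithium exchange, and protonation gives the ynol ether (established ynol ether synthesis from secondary alcohols). The carbinol stereocentre is not involved.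

Step 7
Reactants: 13 ethynyl (1S,2R)-2-phenylcyclohexyl ether
Product: 14 4,4,5,5-tetramethyl-2-[(E)-2-{[(1S,2R)-2-phenylcyclohexyl]oxy}ethenyl]-1,3,2-dioxaborolane
Conditions: HBpin, Cp2Zr(H)Cl (5 mol%), Et3N (10 mol%), CH2Cl2, rt
Reagents that add atoms: pinacolborane, CC1(C)OBOC1(C)C
Why: Catalysed syn hydroboration of the terminal alkyne; boron goes to the terminal carbon (sterics and ynol ether polarisation), so only the E 2-alkoxyvinylboronate should form.

Step 8
Reactants: 14 4,4,5,5-tetramethyl-2-[(E)-2-{[(1S,2R)-2-phenylcyclohexyl]oxy}ethenyl]-1,3,2-dioxaborolane; 15 2-iodo-5-methoxyphenol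
Product: 16 5-methoxy-2-[(E)-2-{[(1S,2R)-2-phenylcyclohexyl]oxy}ethenyl]phenol
Conditions: Pd(dppf)Cl2 (3 mol%), K3PO4, THF–H2O, 60 °C
Reagents that add atoms: none
Why: Suzuki–Miyaura coupling with retention of alkene geometry fixes the E enol ether, which an alkoxymethylene Wittig reaction could not guarantee; the unprotected o-iodophenol reacts as its phenoxide. The product is acid-sensitive, so work-up is at pH 7–8 and chromatography on base-washed silica.

Step 9
Reactants: 8 {7-(allyloxy)-2,2-dimethyl-5-[(triisopropylsilyl)oxy]chroman-8-yl}methanol; 16 5-methoxy-2-[(E)-2-{[(1S,2R)-2-phenylcyclohexyl]oxy}ethenyl]phenol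
Product: 17 7-(allyloxy)-8-({5-methoxy-2-[(E)-2-{[(1S,2R)-2-phenylcyclohexyl]oxy}ethenyl]phenoxy}methyl)-2,2-dimethyl-5-[(triisopropylsilyl)oxy]chroman
Conditions: PPh3, DIAD, THF, 0 °C → rt
Reagents that add atoms: none
Why: Mitsunobu etherification; the phenoxide displaces the oxyphosphonium derivative of the primary benzylic alcohol and forms C11a–O11 under essentially neutral conditions, which suit both the acid-labile benzyl alcohol and the enol ether.

Step 10
Reactants: 17 7-(allyloxy)-8-({5-methoxy-2-[(E)-2-{[(1S,2R)-2-phenylcyclohexyl]oxy}ethenyl]phenoxy}methyl)-2,2-dimethyl-5-[(triisopropylsilyl)oxy]chroman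
Product: 18 8-({5-methoxy-2-[(E)-2-{[(1S,2R)-2-phenylcyclohexyl]oxy}ethenyl]phenoxy}methyl)-2,2-dimethyl-5-[(triisopropylsilyl)oxy]chroman-7-ol
Conditions: Pd(PPh3)4 (5 mol%), morpholine, THF, 0 °C → rt
Reagents that add atoms: none
Why: Tsuji–Trost deallylation; zerovalent palladium ionises the allyl aryl ether and morpholine captures the π-allyl fragment, while silyl ether, enol ether and benzyl aryl ether are inert. The product is kept cold and free of strong base, because loss of the ring-D phenoxide from an o-hydroxybenzyl aryl ether would give a quinone methide prematurely.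

Step 11
Reactants: 18 8-({5-methoxy-2-[(E)-2-{[(1S,2R)-2-phenylcyclohexyl]oxy}ethenyl]phenoxy}methyl)-2,2-dimethyl-5-[(triisopropylsilyl)oxy]chroman-7-ol
Product: 20 (6R,6aR,11aS)-9-methoxy-6-{[(1S,2R)-2-phenylcyclohexyl]oxy}-3-O-(triisopropylsilyl)pterocarpan carrying the 2,2-dimethyldihydropyran ring E at C1–C2 (oxygen on C1; C6a and C11a arranged in space as in the target), via o-quinone methide 19 (not isolated)
Conditions: Ag2O (2.5 equiv), 4 Å MS, toluene, rt, dark
Reagents that add atoms: none
Why: Proposed new method: Ag2O should take two electrons and two protons from the free phenol and its ortho CH2–OAr group to give the o-quinone methide 19 (O5=C4a–C11b=C11a), whose methide carbon C11a carries the ring-D aryloxy group; the nucleophilic enol ether carbon C6a then bonds to C11a and O5 to the oxocarbenium-like C6, an intramolecular inverse-electron-demand hetero-Diels–Alder reaction that may be concerted but asynchronous. The closest known reaction types are intramolecular cycloadditions of oxidatively or thermally generated o-quinone methides with tethered alkenes and intermolecular cycloadditions of o-quinone methides with chiral 2-arylcyclohexyl vinyl ethers; a methide carbon whose aryloxy substituent is also the tether has not been used. Ring C (five-membered) closes by C6a–C11a bond formation across the three-atom tether O11–C10a–C6b, and ring B (six-membered) closes by O5–C6 bond formation as the second bond of the [4+2] array. C11a and C6a: the cis relationship is imposed by the tether, since a trans-fused dihydrobenzofuran–chroman is prohibitively strained, and the absolute sense is set by the auxiliary, whose phenyl group in the s-trans enol ether covers the C6a-Re/C6-Si face so that the heterodiene should add to the C6a-Si/C6-Re face, the (6aS,11aS) arrangement of the target. C6: a third, transient centre; suprafacial addition to the E alkene places the alkoxy group trans to C6b, and the centre is removed in step 12. Regiochemistry follows from polarity (C6a nucleophilic, C11a electrophilic) and from the tether. The step needs oxidation at the ortho CH2–OAr group in preference to the para ring-E methylene, which the α-oxygen (weaker C–H bond, donor-stabilised methide) should secure, while the silyl group on O3 excludes a para-quinone methide through C3 and the sieves keep the water formed from adding to C11a.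

Step 12
Reactants: 20 (6R,6aR,11aS)-9-methoxy-6-{[(1S,2R)-2-phenylcyclohexyl]oxy}-3-O-(triisopropylsilyl)pterocarpan with ring E
Product: 21 (6aS,11aS)-9-methoxy-3-O-(triisopropylsilyl)pterocarpan carrying the 2,2-dimethyldihydropyran ring E at C1–C2 (oxygen on C1)
Conditions: Et3SiH, BF3·OEt2, CH2Cl2, −78 → −40 °C
Reagents that add atoms: none
Why: Ionic hydrogenation of a mixed acetal; BF3 complexes the more basic exocyclic alkoxy oxygen, the O5-stabilised oxocarbenium ion at C6 is reduced by the silane and the auxiliary 9 is released for reuse. The low temperature is meant to keep the C11a–O11 benzylic ether from ionising; C6a and C11a are not touched.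

Step 13
Reactants: 21 (6aS,11aS)-9-methoxy-3-O-(triisopropylsilyl)pterocarpan with ring E
Product: 22 (6aS,11aS)-3-hydroxy-9-methoxypterocarpan carrying the 2,2-dimethyldihydropyran ring E at C1–C2 (oxygen on C1), the target
Conditions: Bu4NF, AcOH, THF, 0 °C → rt
Reagents that add atoms: none
Why: Fluoride cleaves the aryl silyl ether; buffering with acetic acid avoids a strongly basic phenoxide medium. No stereocentre is involved.

## Compound list

1 | 2,4,6-trihydroxybenzaldehyde | O=Cc1c(O)cc(O)cc1O | starting material
2 | 2,6-dihydroxy-4-[(triisopropylsilyl)oxy]benzaldehyde | O=Cc1c(O)cc(O[Si](C(C)C)(C(C)C)C(C)C)cc1O | intermediate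
3 | 3-chloro-3-methylbut-1-yne | CC(C)(Cl)C#C | starting material
4 | 2-hydroxy-6-[(2-methylbut-3-yn-2-yl)oxy]-4-[(triisopropylsilyl)oxy]benzaldehyde | CC(C)(C#C)Oc1cc(O[Si](C(C)C)(C(C)C)C(C)C)cc(O)c1C=O | intermediate (not isolated)
5 | 7-hydroxy-2,2-dimethyl-5-[(triisopropylsilyl)oxy]-2H-chromene-8-carbaldehyde | CC1(C)C=Cc2c(O[Si](C(C)C)(C(C)C)C(C)C)cc(O)c(C=O)c2O1 | intermediate
6 | 7-hydroxy-2,2-dimethyl-5-[(triisopropylsilyl)oxy]chroman-8-carbaldehyde | CC1(C)CCc2c(O[Si](C(C)C)(C(C)C)C(C)C)cc(O)c(C=O)c2O1 | intermediate
7 | 7-(allyloxy)-2,2-dimethyl-5-[(triisopropylsilyl)oxy]chroman-8-carbaldehyde | CC1(C)CCc2c(O[Si](C(C)C)(C(C)C)C(C)C)cc(OCC=C)c(C=O)c2O1 | intermediate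
8 | {7-(allyloxy)-2,2-dimethyl-5-[(triisopropylsilyl)oxy]chroman-8-yl}methanol | CC1(C)CCc2c(O[Si](C(C)C)(C(C)C)C(C)C)cc(OCC=C)c(CO)c2O1 | intermediate
9 | (1S,2R)-(+)-trans-2-phenylcyclohexan-1-ol | O[C@H]1CCCC[C@@H]1c1ccccc1 | starting material
10 | trichloroethylene | ClC=C(Cl)Cl | starting material
11 | (E)-1,2-dichlorovinyl (1S,2R)-2-phenylcyclohexyl ether | Cl/C=C(/Cl)O[C@H]1CCCC[C@@H]1c1ccccc1 | intermediate (not isolated)
12 | lithium {[(1S,2R)-2-phenylcyclohexyl]oxy}acetylide | [Li]C#CO[C@H]1CCCC[C@@H]1c1ccccc1 | intermediate (not isolated)
13 | ethynyl (1S,2R)-2-phenylcyclohexyl ether | C#CO[C@H]1CCCC[C@@H]1c1ccccc1 | intermediate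
14 | 4,4,5,5-tetramethyl-2-[(E)-2-{[(1S,2R)-2-phenylcyclohexyl]oxy}ethenyl]-1,3,2-dioxaborolane | CC1(C)OB(/C=C/O[C@H]2CCCC[C@@H]2c2ccccc2)OC1(C)C | intermediate
15 | 2-iodo-5-methoxyphenol | COc1ccc(I)c(O)c1 | starting material
16 | 5-methoxy-2-[(E)-2-{[(1S,2R)-2-phenylcyclohexyl]oxy}ethenyl]phenol | COc1ccc(/C=C/O[C@H]2CCCC[C@@H]2c2ccccc2)c(O)c1 | intermediate
17 | 7-(allyloxy)-8-({5-methoxy-2-[(E)-2-{[(1S,2R)-2-phenylcyclohexyl]oxy}ethenyl]phenoxy}methyl)-2,2-dimethyl-5-[(triisopropylsilyl)oxy]chroman | CC1(C)CCc2c(O[Si](C(C)C)(C(C)C)C(C)C)cc(OCC=C)c(COc3cc(OC)ccc3/C=C/O[C@H]3CCCC[C@@H]3c3ccccc3)c2O1 | intermediate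
18 | 8-({5-methoxy-2-[(E)-2-{[(1S,2R)-2-phenylcyclohexyl]oxy}ethenyl]phenoxy}methyl)-2,2-dimethyl-5-[(triisopropylsilyl)oxy]chroman-7-ol (key-step precursor) | CC1(C)CCc2c(O[Si](C(C)C)(C(C)C)C(C)C)cc(O)c(COc3cc(OC)ccc3/C=C/O[C@H]3CCCC[C@@H]3c3ccccc3)c2O1 | intermediate
19 | 8-[({5-methoxy-2-[(E)-2-{[(1S,2R)-2-phenylcyclohexyl]oxy}ethenyl]phenyl}oxy)methylidene]-2,2-dimethyl-5-[(triisopropylsilyl)oxy]-3,4-dihydro-2H-chromen-7(8H)-one (o-quinone methide) | O=C1C=C(O[Si](C(C)C)(C(C)C)C(C)C)C2=C(OC(C)(C)CC2)C1=COc1cc(OC)ccc1/C=C/O[C@H]1CCCC[C@@H]1c1ccccc1 | intermediate (not isolated)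
20 | (6R,6aR,11aS)-9-methoxy-6-{[(1S,2R)-2-phenylcyclohexyl]oxy}-3-O-(triisopropylsilyl)pterocarpan with ring E at C1–C2; 6-alkoxy group trans to C6b | COc1ccc2c(c1)O[C@@H]1c3c(cc(O[Si](C(C)C)(C(C)C)C(C)C)c4c3OC(C)(C)CC4)O[C@@H](O[C@H]3CCCC[C@@H]3c3ccccc3)[C@H]21 | intermediate
21 | (6aS,11aS)-9-methoxy-3-O-(triisopropylsilyl)pterocarpan with ring E at C1–C2 | COc1ccc2c(c1)O[C@@H]1c3c(cc(O[Si](C(C)C)(C(C)C)C(C)C)c4c3OC(C)(C)CC4)OC[C@H]21 | intermediate
22 | (6aS,11aS)-3-hydroxy-9-methoxypterocarpan with the 2,2-dimethyldihydropyran ring E at C1–C2 (oxygen on C1) | COc1ccc2c(c1)O[C@@H]1c3c(cc(O)c4c3OC(C)(C)CC4)OC[C@H]21 | target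

## Step count and risks

Total: 13 steps. Longest linear sequence: 10 steps (steps 1–5 and 9–13); the auxiliary branch (steps 6–8) joins at step 9.

**Step 11 (key step, new method).**
- What may go wrong: insufficient facial discrimination by the auxiliary, since the sense depends on the enol ether reacting through one conformer; oxidation at the ring-E methylene para to the free phenol instead of at the ortho CH2–OAr group, which would dehydrogenate ring E; and capture of the methide carbon by water or expulsion of the ring-D phenoxide before the cycloaddition.
- Fallback (known chemistry, catalyst control instead of auxiliary control): it sets out from 8 and returns at 21. 8 is etherified under Mitsunobu conditions with methyl (2-hydroxy-4-methoxyphenyl)acetate to give the arylacetate F1. Diazo transfer with 4-acetamidobenzenesulfonyl azide and DBU gives the aryldiazoacetate F2. Rh2(S-DOSP)4 or its enantiomer, whichever delivers the required series, should insert the carbene into the benzylic O–CH2 bond to give the cis-2-aryl-2,3-dihydrobenzofuran-3-carboxylate F3. LiBH4 reduction gives the primary alcohol F4, deallylation as in step 10 gives the phenol alcohol F5, and Mitsunobu closure of O5 on C6 gives 21.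

**Step 12.**
- What may go wrong: ionisation of the C11a–O11 benzylic ether by the Lewis acid with reductive opening of ring C, or endocyclic cleavage of the acetal; the trioxygenated ring A stabilises a cation at C11a unusually well.
- Fallback (no Lewis acid, no silane): it sets out from 20 and returns at 21. The acetal is hydrolysed with pyridinium p-toluenesulfonate in wet acetone to the lactol F6, with recovery of 9. NaBH4 at −20 °C reduces the open hydroxy-aldehyde form to the phenol alcohol F5 (the compound of that label in the fallback to step 11), and Mitsunobu closure gives 21.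

**Step 8.**
- What may go wrong: acid-catalysed addition of the free ortho hydroxyl to the enol ether during work-up or chromatography, with ring closure and loss of the auxiliary, or protodeboronation of 14.
- Fallback (enol ether installed after the ether bond): it sets out from 8 and 9 and returns at 17. 9 is converted with paraformaldehyde and HCl into the chloromethyl ether F7 and with PPh3 into the phosphonium chloride F8. 8 is coupled under Mitsunobu conditions with 2-hydroxy-4-methoxybenzaldehyde to give the aldehyde F9. Wittig reaction of F9 with the ylide from F8 (KHMDS, THF, −78 °C) gives 17 together with its Z isomer F10, from which 17 is separated by chromatography. The price is the loss of geometric control.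

**Step 2.**
- What may go wrong: incomplete or double O-alkylation of the hydrogen-bonded hydroxyls, or loss of the para silyl group under the amidine base.
- Fallback (different ring construction): it sets out from 2 and returns at 5. Condensation of 2 with 3-methylbut-2-enal (ethylenediammonium diacetate, toluene, 110 °C) proceeds by C-alkylation next to O2, dehydration and oxa-6π electrocyclisation to give 5 directly; the silyl group on O4 again fixes the regiochemistry. No new compound is made.

## Further compounds

F1 | step 11 | methyl 2-[2-({7-(allyloxy)-2,2-dimethyl-5-[(triisopropylsilyl)oxy]chroman-8-yl}methoxy)-4-methoxyphenyl]acetate | COC(=O)Cc1ccc(OC)cc1OCc1c(OCC=C)cc(O[Si](C(C)C)(C(C)C)C(C)C)c2CCC(C)(C)Oc12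
F2 | step 11 | methyl 2-diazo-2-[2-({7-(allyloxy)-2,2-dimethyl-5-[(triisopropylsilyl)oxy]chroman-8-yl}methoxy)-4-methoxyphenyl]acetate | COC(=O)C(=[N+]=[N-])c1ccc(OC)cc1OCc1c(OCC=C)cc(O[Si](C(C)C)(C(C)C)C(C)C)c2CCC(C)(C)Oc12
F3 | step 11 | methyl cis-2-{7-(allyloxy)-2,2-dimethyl-5-[(triisopropylsilyl)oxy]chroman-8-yl}-6-methoxy-2,3-dihydrobenzofuran-3-carboxylate | COc1ccc2c(c1)O[C@H](c1c(OCC=C)cc(O[Si](C(C)C)(C(C)C)C(C)C)c3CCC(C)(C)Oc13)[C@@H]2C(=O)OC
F4 | step 11 | (cis-2-{7-(allyloxy)-2,2-dimethyl-5-[(triisopropylsilyl)oxy]chroman-8-yl}-6-methoxy-2,3-dihydrobenzofuran-3-yl)methanol | COc1ccc2c(c1)O[C@H](c1c(OCC=C)cc(O[Si](C(C)C)(C(C)C)C(C)C)c3CCC(C)(C)Oc13)[C@@H]2CO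
F5 | step 11 | 8-[cis-3-(hydroxymethyl)-6-methoxy-2,3-dihydrobenzofuran-2-yl]-2,2-dimethyl-5-[(triisopropylsilyl)oxy]chroman-7-ol | COc1ccc2c(c1)O[C@H](c1c(O)cc(O[Si](C(C)C)(C(C)C)C(C)C)c3CCC(C)(C)Oc13)[C@@H]2CO
F6 | step 12 | (6aR,11aS)-6-hydroxy-9-methoxy-3-O-(triisopropylsilyl)pterocarpan with ring E (lactol, both C6 epimers) | COc1ccc2c(c1)O[C@@H]1c3c(cc(O[Si](C(C)C)(C(C)C)C(C)C)c4c3OC(C)(C)CC4)OC(O)[C@H]21
F7 | step 8 | chloromethyl (1S,2R)-2-phenylcyclohexyl ether | ClCO[C@H]1CCCC[C@@H]1c1ccccc1
F8 | step 8 | ({[(1S,2R)-2-phenylcyclohexyl]oxy}methyl)triphenylphosphonium chloride | [Cl-].c1ccccc1[P+](c1ccccc1)(c1ccccc1)CO[C@H]1CCCC[C@@H]1c1ccccc1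
F9 | step 8 | 2-({7-(allyloxy)-2,2-dimethyl-5-[(triisopropylsilyl)oxy]chroman-8-yl}methoxy)-4-methoxybenzaldehyde | COc1ccc(C=O)c(OCc2c(OCC=C)cc(O[Si](C(C)C)(C(C)C)C(C)C)c3CCC(C)(C)Oc23)c1
F10 | step 8 | Z isomer of 17 | CC1(C)CCc2c(O[Si](C(C)C)(C(C)C)C(C)C)cc(OCC=C)c(COc3cc(OC)ccc3/C=C\O[C@H]3CCCC[C@@H]3c3ccccc3)c2O1
F0 | step 2 | none | none
A1 | alternative 1 | ring A/B/E 2H-chromene with C6a=C11a double bond, 3-O-TIPS | CC1(C)CCc2c(O[Si](C(C)C)(C(C)C)C(C)C)cc3OCC=Cc3c2O1
A2 | alternative 1 | 2-methoxy-1,4-benzoquinone | COC1=CC(=O)C=CC1=O
A3 | alternative 1 | (6aS,11aS)-8-hydroxy-9-methoxy-3-O-(triisopropylsilyl)pterocarpan with ring E | COc1c(O)cc2c(c1)O[C@@H]1c3c(cc(O[Si](C(C)C)(C(C)C)C(C)C)c4c3OC(C)(C)CC4)OC[C@H]21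
A4 | alternative 2 | (6aS,11aS)-9-methoxy-1-[(2-methylbut-3-yn-2-yl)oxy]-3-O-(tert-butyldimethylsilyl)pterocarpan | COc1ccc2c(c1)O[C@@H]1c3c(cc(O[Si](C)(C)C(C)(C)C)cc3OC(C)(C)C#C)OC[C@H]21
A5 | alternative 2 | 3-O-TBS chromene analogue of the target (ring E unsaturated) | COc1ccc2c(c1)O[C@@H]1c3c(cc(O[Si](C)(C)C(C)(C)C)c4c3OC(C)(C)C=C4)OC[C@H]21
A6 | alternative 3 | methyl 2-diazo-2-[2-({5,7-bis[(tert-butyldimethylsilyl)oxy]-2,2-dimethylchroman-8-yl}methoxy)-4-methoxyphenyl]acetate | COC(=O)C(=[N+]=[N-])c1ccc(OC)cc1OCc1c(O[Si](C)(C)C(C)(C)C)cc(O[Si](C)(C)C(C)(C)C)c2CCC(C)(C)Oc12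
A7 | alternative 3 | methyl cis-2-{5,7-bis[(tert-butyldimethylsilyl)oxy]-2,2-dimethylchroman-8-yl}-6-methoxy-2,3-dihydrobenzofuran-3-carboxylate | COc1ccc2c(c1)O[C@H](c1c(O[Si](C)(C)C(C)(C)C)cc(O[Si](C)(C)C(C)(C)C)c3CCC(C)(C)Oc13)[C@@H]2C(=O)OC
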